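## Analysis of the target

The target is a flavone: a 4H-chromen-4-one in which a benzo ring (ring A) is fused to a 4-pyranone (ring C), with a 3,4,5-trimethoxyphenyl group (ring B) on C2. It has no stereocentre and no stereogenic double bond, so the problem is one of connectivity and regiochemistry only. Ring A carries 5-OH (hydrogen-bonded to the C4 carbonyl), C6–H, 7-OH and 8-OMe; C8a bears the ring oxygen O1 and C4a the carbonyl carbon C4. The sensitive features are the two free phenols on an electron-rich phloroglucinol-type ring and the reducible C2=C3 bond. The 5,7-dihydroxy-8-methoxy pattern can also isomerise to the 6-methoxy pattern in hot strong acid through opening and reclosure of ring C (Wessely–Moser rearrangement). The difficulty is that four methyl ethers and two free hydroxyls coexist, so a global demethylation is excluded and every oxygen must be differentiated from the outset. In addition, C4a has two oxygen-bearing neighbours, and the choice of which one becomes O1 decides between the 8-methoxy and the 6-methoxy flavone. The strategy rests on C4 being a single carbon that links C4a to the C3=C2 unit carrying ring B. C4 can therefore come from carbon monoxide, C3 and C2 from a terminal arylacetylene, and the O1–C2 bond from a phenol next to a halogen on the future C4a.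

## Retrosynthetic reasoning

**14 to 13.** The last bond cut is the O–CH2 bond of a benzyl ether on the C5 oxygen. This group is required by the ring closure further back: only if the C5 oxygen is masked can the C8a oxygen alone become O1. Benzyl is chosen because hydrogenolysis is neutral, leaves the four methyl ethers alone and avoids the acid that could start a Wessely–Moser isomerisation.

**13 to 8, 9 and 10.** Ring C is opened at three bonds at once: C4a–C4, C4–C3 and O1–C2. This cut reduces the flavone to three simple parts: ring A as the iodophenol 8, ring B with C2 and C3 as the alkyne 9, and C4 as carbon monoxide 10. The forward reaction must insert 10 between the aryl carbon and the alkyne terminus to give the ynone 11. It must then close the phenol oxygen on the distal alkyne carbon in the 6-endo sense, which a secondary-amine medium secures through the aminoenone 12. In 8 the second hydroxyl is para to the iodine and cannot take part, so it is left free and a protecting-group step is saved.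

**8 to 7.** The C–I bond is cut. Diol 7 has a mirror plane through C2 and C5, so its two unsubstituted ring carbons are equivalent, and each is ortho to one hydroxyl and para to the other. Electrophilic iodination can therefore give only one mono-iodide; the forward reaction has only to stop after one iodine.

**7 to 6, and 6 to 4 and 5.** The two hydroxyls of 7 are released from the bis-acetal 6. The benzyl group is introduced earlier, on phenol 4, where the C5 oxygen is the only free hydroxyl, by alkylation with 5. This order differentiates the C5 oxygen from the other two without any selectivity problem.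

**4 to 2 (through 3), and 2 to 1.** The C5–O bond is cut. C5 is meta to both flanking oxygens and is not reached by electrophilic substitution, but it is the only ring C–H of 2 without an ortho substituent. A sterically controlled iridium-catalysed C–H borylation should therefore give the boronate 3, which is oxidised in the same flask to 4. Compound 2 comes from commercial 1, which already holds the future 8-methoxy group between its two oxygens.

## Alternatives that were turned down

**Alternative 1: ring C closed at carbon by an intramolecular ester Wittig reaction.** The C2=C3 bond is disconnected. On heating, the ylide carbon of the keto-stabilised phosphorane A2 attacks the neighbouring 3,4,5-trimethoxybenzoate carbonyl and gives the bis-benzyl flavone A1 with loss of the phosphine oxide.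
- For: all atoms of ring C are in place before closure, only a six-membered ring can form, and no metal catalyst or pressurised gas is needed. On the reliability of the ring closure itself this route is at least as strong as the chosen one.
- Against: A2 has to be made from the acetophenone A3, whose free hydroxyl must be the one between the acetyl and the methoxy group. The two hydroxyls ortho to the acetyl group differ only by that neighbouring methoxy, so the 8- versus 6-methoxy question is moved to an early dibenzylation with nothing in the structure to settle it.
- Further against: the sequence needs aroylation, α-bromination of a ketone on a ring with one very nucleophilic free position, phosphonium salt formation and ylide generation. It is linear, produces stoichiometric phosphorus waste and ends with two benzyl ethers to remove.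
- Comparison: the chosen route answers the regiochemical question through the symmetry of 7 and a single blocking group, and it is shorter and convergent.

**Alternative 2: ring A built by Moore ring expansion of a pyranonyl cyclobutenone.** The C4a–C5 bond is disconnected and ring A is traced back to a four-membered ring. Heating the cyclobutenone A5 opens it to a dienylketene, which closes by six-electron electrocyclisation onto the neighbouring pyranone CH; tautomerisation gives the phenol A4.
- For: every oxygen of ring A is placed by the construction of the four-carbon unit, so the 8-methoxy position is unambiguous, and the 5-hydroxyl emerges free and already distinguished from the 7-oxygen. On regiochemical certainty this route is stronger than any route that relies on a blocking group.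
- Against: A5 requires a metallated 2-aryl-4-pyranone, itself an electrophile, to add regioselectively to an unsymmetrical cyclobutenedione, followed by methylation of a hindered tertiary alkoxide.
- Further against: the electrocyclisation must occur onto an electron-poor pyranone double bond instead of an arene, for which support is thin. The 7-isopropyl ether must then be cleaved with a Lewis acid next to four methyl ethers.
- Comparison: the sequence is clearly longer and its uncertainty is spread over several steps. The chosen route confines the uncertainty to one well-known reaction type.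

**Alternative 3: O1–C8a formed by oxa-Michael addition to an acylquinone.** The O1–C8a bond is disconnected. Ag2O oxidises the hydroquinone diketone A7 to the acylquinone A8, and the enol oxygen of the diketone adds to the quinone CH between the acyl-bearing carbon and a quinone carbonyl. Tautomerisation then gives the 5,8-dihydroxyflavone A6.
- For: O1 need not be on ring A beforehand, only one quinone carbon is within reach of the enol oxygen, and the C–O bond is formed without a palladium catalyst or CO. The chelated 5-hydroxyl of A6 is less nucleophilic than the 8-hydroxyl, so the later 8-O-methylation should be selective. On these points the route is as strong as the chosen one.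
- Against: acylquinones are strongly electrophilic and oxidising, so intermolecular addition, attack at the benzyloxy-bearing carbon and over-oxidation of the hydroquinone product A6 by the same oxidant all threaten the step.
- Further against: A7 needs a hydroquinone with three differentiated oxygens and a separately installed diketone chain, and a methylation and a debenzylation follow the key step.
- Comparison: the chosen route brings the 8-methoxy group in with compound 1 and reaches the target one step after the key step.

Key step: step 6

Remark on the chemistry: 1, 5, 9 and 10 are taken as purchased. Intermediate 12 is drawn as its E isomer, but its double-bond geometry is neither controlled nor relevant to the ring closure.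

## Route

Step 1
Reactants: 1 2-methoxybenzene-1,3-diol (2-methoxyresorcinol)
Product: 2 2-methoxy-1,3-bis(methoxymethoxy)benzene
Conditions: NaH, MOMCl, THF/DMF, 0 °C to rt
Reagents that add atoms: chloromethyl methyl ether, COCCl
Why: Williamson-type O-alkylation of both phenoxides by the reactive α-chloro ether should give the bis-acetal; the acetals are inert to the borylation, to basic peroxide and to the later benzylation, and they leave C5–H as the only ring hydrogen without an ortho substituent.

Step 2
Reactants: 2 2-methoxy-1,3-bis(methoxymethoxy)benzene
Product: 4 4-methoxy-3,5-bis(methoxymethoxy)phenol, via pinacol arylboronate 3 (not isolated)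
Conditions: [Ir(OMe)(cod)]2 (1.5 mol%), 4,4'-di-tert-butyl-2,2'-bipyridine (3 mol%), B2pin2, THF, 80 °C; then aq. NaOH, H2O2, 0 °C
Reagents that add atoms: bis(pinacolato)diboron, CC1(C)OB(OC1(C)C)B1OC(C)(C)C(C)(C)O1 (boron of intermediate 3); hydrogen peroxide, OO (new oxygen of 4)
Why: Iridium-catalysed aromatic C–H borylation is sterically controlled, so only C5–H, the one ring hydrogen with no ortho substituent, should react; basic peroxide then converts C–B into C–O at the same carbon by aryl migration from boron to oxygen.

Step 3
Reactants: 4 4-methoxy-3,5-bis(methoxymethoxy)phenol; 5 benzyl bromide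
Product: 6 5-(benzyloxy)-2-methoxy-1,3-bis(methoxymethoxy)benzene
Conditions: K2CO3, DMF, rt
Reagents that add atoms: none
Why: Williamson etherification of the only free phenol; the acetals are stable to base and no competing hydroxyl is present.

Step 4
Reactants: 6 5-(benzyloxy)-2-methoxy-1,3-bis(methoxymethoxy)benzene
Product: 7 5-(benzyloxy)-2-methoxybenzene-1,3-diol
Conditions: conc. HCl (cat.), MeOH, 40 °C
Reagents that add atoms: none
Why: Acid-catalysed transacetalisation to methanol should cleave both methoxymethyl acetals, the large excess of methanol trapping the methoxymethyl cation before it can attack the electron-rich ring; the benzyl and methyl ethers are stable to dilute acid at this temperature.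

Step 5
Reactants: 7 5-(benzyloxy)-2-methoxybenzene-1,3-diol
Product: 8 5-(benzyloxy)-4-iodo-2-methoxybenzene-1,3-diol
Conditions: NIS (1.0 equiv, slow addition), MeCN, −30 to 0 °C, dark
Reagents that add atoms: N-iodosuccinimide, O=C1CCC(=O)N1I
Why: Electrophilic aromatic iodination; C4 and C6 are the only free positions, are equivalent by the mirror symmetry of 7 and are each ortho and para to a hydroxyl, so one equivalent of iodinating agent at low temperature should give the single mono-iodide.

Step 6
Reactants: 8 5-(benzyloxy)-4-iodo-2-methoxybenzene-1,3-diol; 9 5-ethynyl-1,2,3-trimethoxybenzene; 10 carbon monoxide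
Product: 13 5-(benzyloxy)-7-hydroxy-8-methoxy-2-(3,4,5-trimethoxyphenyl)-4H-chromen-4-one, via aryl ynone 11 (not isolated), via diethylaminoenone 12 (not isolated)
Conditions: PdCl2(PPh3)2 (5 mol%), CO (20 atm), Et2NH, 120 °C
Reagents that add atoms: diethylamine, CCNCC (present only in intermediate 12)
Why: The divalent palladium precatalyst PdCl2(PPh3)2 is reduced in the amine to zerovalent palladium, which inserts into the C–I bond of 8, and migratory insertion of 10 gives ArC(O)PdI(PPh3)2 and with it the C4a–C4 bond. The amine-deprotonated alkyne 9 is transferred to palladium and reductive elimination forms C4–C3, giving the ortho-hydroxyaryl ynone 11 in a copper-free carbonylative Sonogashira coupling. Diethylamine adds in conjugate fashion to 11 to give the β-aminoenone 12, and the neighbouring phenoxide attacks its β-carbon and expels the amine in a 6-endo-trig addition–elimination that forms O1–C2 and closes ring C. The closest known reaction type is the palladium-catalysed carbonylative annulation of 2-iodophenols with terminal alkynes in a secondary amine to give flavones and chromones. No stereocentre is formed. Three selectivities are needed: CO insertion before alkynyl transfer, which CO pressure, the absence of copper and the two ortho substituents on ArPdI(PPh3)2 favour; 6-endo closure instead of 5-exo closure to an aurone, which the aminoenone secures because its β-carbon is the only electrophilic site left; and the choice of ring oxygen, which the substrate fixes because the only free hydroxyl ortho to iodine lies between iodine and methoxy, the other ortho oxygen being benzylated and the second hydroxyl para to iodine.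

Step 7
Reactants: 13 5-(benzyloxy)-7-hydroxy-8-methoxy-2-(3,4,5-trimethoxyphenyl)-4H-chromen-4-one
Product: 14 5,7-dihydroxy-8-methoxy-2-(3,4,5-trimethoxyphenyl)-4H-chromen-4-one (3',4',5'-trimethoxywogonin)
Conditions: H2 (1 atm), 10% Pd/C, EtOAc/MeOH, rt
Reagents that add atoms: none
Why: Heterogeneous hydrogenolysis of the aryl benzyl ether under neutral conditions; the C2=C3 bond belongs to the conjugated pyranone and should be reduced much more slowly at 1 atm if the reaction is stopped once 13 is consumed, and the absence of acid excludes Wessely–Moser isomerisation.

## Compound list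

1 | 2-methoxybenzene-1,3-diol (2-methoxyresorcinol) | COc1c(O)cccc1O | starting material
2 | 2-methoxy-1,3-bis(methoxymethoxy)benzene | COCOc1cccc(OCOC)c1OC | intermediate
3 | 2-[4-methoxy-3,5-bis(methoxymethoxy)phenyl]-4,4,5,5-tetramethyl-1,3,2-dioxaborolane | COCOc1cc(B2OC(C)(C)C(C)(C)O2)cc(OCOC)c1OC | intermediate (not isolated)
4 | 4-methoxy-3,5-bis(methoxymethoxy)phenol | COCOc1cc(O)cc(OCOC)c1OC | intermediate
5 | benzyl bromide | BrCc1ccccc1 | starting material
6 | 5-(benzyloxy)-2-methoxy-1,3-bis(methoxymethoxy)benzene | COCOc1cc(OCc2ccccc2)cc(OCOC)c1OC | intermediate
7 | 5-(benzyloxy)-2-methoxybenzene-1,3-diol | COc1c(O)cc(OCc2ccccc2)cc1O | intermediate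
8 | 5-(benzyloxy)-4-iodo-2-methoxybenzene-1,3-diol | COc1c(O)cc(OCc2ccccc2)c(I)c1O | intermediate
9 | 5-ethynyl-1,2,3-trimethoxybenzene | C#Cc1cc(OC)c(OC)c(OC)c1 | starting material
10 | carbon monoxide | [C-]#[O+] | starting material
11 | 1-[6-(benzyloxy)-2,4-dihydroxy-3-methoxyphenyl]-3-(3,4,5-trimethoxyphenyl)prop-2-yn-1-one | COc1cc(C#CC(=O)c2c(O)c(OC)c(O)cc2OCc2ccccc2)cc(OC)c1OC | intermediate (not isolated)
12 | (E)-1-[6-(benzyloxy)-2,4-dihydroxy-3-methoxyphenyl]-3-(diethylamino)-3-(3,4,5-trimethoxyphenyl)prop-2-en-1-one | CCN(CC)/C(=C/C(=O)c1c(O)c(OC)c(O)cc1OCc1ccccc1)c1cc(OC)c(OC)c(OC)c1 | intermediate (not isolated)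
13 | 5-(benzyloxy)-7-hydroxy-8-methoxy-2-(3,4,5-trimethoxyphenyl)-4H-chromen-4-one | COc1cc(-c2cc(=O)c3c(OCc4ccccc4)cc(O)c(OC)c3o2)cc(OC)c1OC | intermediate
14 | 5,7-dihydroxy-8-methoxy-2-(3,4,5-trimethoxyphenyl)-4H-chromen-4-one | COc1cc(-c2cc(=O)c3c(O)cc(O)c(OC)c3o2)cc(OC)c1OC | target

Total step count: 7. Longest linear sequence: 7 steps (1 to 14); 5, 9 and 10 enter as purchased materials.

## Steps least certain to work

**Step 6 (key step).** The most likely failure is diversion of ArC(O)PdI(PPh3)2 by the amine solvent (aminocarbonylation), or alkynyl transfer before CO insertion followed by furan closure. Both become more likely because oxidative addition into the electron-rich C–I bond with two ortho substituents is slow and the free phenoxide can bind palladium.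
- Fallback: the same three bonds are built without palladium or CO gas, with C4 supplied by a formyl group.
- It sets out from 6. Ortho-lithiation between the acetal and the benzyloxy group (n-BuLi, THF, 0 °C) and quenching with DMF should give 6-(benzyloxy)-3-methoxy-2,4-bis(methoxymethoxy)benzaldehyde F1.
- Addition of the lithium acetylide of 9 (n-BuLi, THF, −78 °C) should give the racemic propargylic alcohol 1-[6-(benzyloxy)-3-methoxy-2,4-bis(methoxymethoxy)phenyl]-3-(3,4,5-trimethoxyphenyl)prop-2-yn-1-ol F2.
- Oxidation with MnO2 in CH2Cl2 should give the ynone 1-[6-(benzyloxy)-3-methoxy-2,4-bis(methoxymethoxy)phenyl]-3-(3,4,5-trimethoxyphenyl)prop-2-yn-1-one F3.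
- Methanolic HCl should remove both acetals to give 11, and diethylamine in ethanol should then close ring C through 12. The path rejoins the route at 13.

**Step 5.** The likely failure is a second iodination at the remaining equivalent position, or oxidative degradation of the very electron-rich diol and of the light- and air-sensitive product.
- Fallback: the iodine is placed by directed metalation, which cannot over-iodinate.
- It sets out from 6. n-BuLi (THF, 0 °C) followed by I2 should give 1-(benzyloxy)-2-iodo-4-methoxy-3,5-bis(methoxymethoxy)benzene F4.
- Brief treatment with HCl in methanol at room temperature should remove the acetals. The path rejoins at 8.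

**Step 4.** The likely failure is alkylation of the highly nucleophilic ring of 7 by the methoxymethyl cation or by formaldehyde equivalents, leading to methylene-bridged dimers.
- Fallback: the hydroxyls are protected with fluoride-labile groups, so that no carbon electrophile is released at the deprotection.
- It sets out from 1. TIPSCl and imidazole in DMF should give 2-methoxy-1,3-bis[(triisopropylsilyl)oxy]benzene F5.
- Borylation as in step 2 should give 2-{4-methoxy-3,5-bis[(triisopropylsilyl)oxy]phenyl}-4,4,5,5-tetramethyl-1,3,2-dioxaborolane F6.
- Oxidation with NaBO3·4H2O in THF/water should give 4-methoxy-3,5-bis[(triisopropylsilyl)oxy]phenol F7.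
- Benzylation with 5 and K2CO3 in acetone should give 5-(benzyloxy)-2-methoxy-1,3-bis[(triisopropylsilyl)oxy]benzene F8.
- Tetrabutylammonium fluoride buffered with acetic acid (THF, 0 °C) should remove both silyl groups. The path rejoins at 7.

**Step 7.** The likely failure is over-reduction of the C2=C3 bond to the flavanone on extended exposure, or stalling of the hydrogenolysis through catalyst poisoning by traces of iodide or amine carried over from step 6.
- Fallback: the benzyl ether is cleaved by a Lewis acid instead of by reduction.
- It sets out from 13. BCl3 with pentamethylbenzene as cation scavenger (CH2Cl2, −78 °C) should remove the benzyl group, which lies peri to the C4 carbonyl and is activated by chelation, while the methyl ethers survive at this temperature.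
- The path arrives directly at 14; no new compound (F0) is formed on it.

## Further compounds

F1 | step 6 | 6-(benzyloxy)-3-methoxy-2,4-bis(methoxymethoxy)benzaldehyde | COCOc1cc(OCc2ccccc2)c(C=O)c(OCOC)c1OC
F2 | step 6 | 1-[6-(benzyloxy)-3-methoxy-2,4-bis(methoxymethoxy)phenyl]-3-(3,4,5-trimethoxyphenyl)prop-2-yn-1-ol (racemic) | COCOc1cc(OCc2ccccc2)c(C(O)C#Cc2cc(OC)c(OC)c(OC)c2)c(OCOC)c1OC
F3 | step 6 | 1-[6-(benzyloxy)-3-methoxy-2,4-bis(methoxymethoxy)phenyl]-3-(3,4,5-trimethoxyphenyl)prop-2-yn-1-one | COCOc1cc(OCc2ccccc2)c(C(=O)C#Cc2cc(OC)c(OC)c(OC)c2)c(OCOC)c1OC
F4 | step 5 | 1-(benzyloxy)-2-iodo-4-methoxy-3,5-bis(methoxymethoxy)benzene | COCOc1cc(OCc2ccccc2)c(I)c(OCOC)c1OC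
F5 | step 4 | 2-methoxy-1,3-bis[(triisopropylsilyl)oxy]benzene | COc1c(O[Si](C(C)C)(C(C)C)C(C)C)cccc1O[Si](C(C)C)(C(C)C)C(C)C
F6 | step 4 | 2-{4-methoxy-3,5-bis[(triisopropylsilyl)oxy]phenyl}-4,4,5,5-tetramethyl-1,3,2-dioxaborolane | COc1c(O[Si](C(C)C)(C(C)C)C(C)C)cc(B2OC(C)(C)C(C)(C)O2)cc1O[Si](C(C)C)(C(C)C)C(C)C
F7 | step 4 | 4-methoxy-3,5-bis[(triisopropylsilyl)oxy]phenol | COc1c(O[Si](C(C)C)(C(C)C)C(C)C)cc(O)cc1O[Si](C(C)C)(C(C)C)C(C)C
F8 | step 4 | 5-(benzyloxy)-2-methoxy-1,3-bis[(triisopropylsilyl)oxy]benzene | COc1c(O[Si](C(C)C)(C(C)C)C(C)C)cc(OCc2ccccc2)cc1O[Si](C(C)C)(C(C)C)C(C)C
F0 | step 7 | none | none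
A1 | alternative 1 | 5,7-bis(benzyloxy)-8-methoxy-2-(3,4,5-trimethoxyphenyl)-4H-chromen-4-one | COc1cc(-c2cc(=O)c3c(OCc4ccccc4)cc(OCc4ccccc4)c(OC)c3o2)cc(OC)c1OC
A2 | alternative 1 | 3,5-bis(benzyloxy)-2-methoxy-6-[(triphenyl-λ5-phosphanylidene)acetyl]phenyl 3,4,5-trimethoxybenzoate | COc1cc(C(=O)Oc2c(OC)c(OCc3ccccc3)cc(OCc3ccccc3)c2C(=O)C=P(c2ccccc2)(c2ccccc2)c2ccccc2)cc(OC)c1OC
A3 | alternative 1 | 1-[4,6-bis(benzyloxy)-2-hydroxy-3-methoxyphenyl]ethan-1-one | CC(=O)c1c(O)c(OC)c(OCc2ccccc2)cc1OCc1ccccc1
A4 | alternative 2 | 5-hydroxy-7-isopropoxy-8-methoxy-2-(3,4,5-trimethoxyphenyl)-4H-chromen-4-one | COc1cc(-c2cc(=O)c3c(O)cc(OC(C)C)c(OC)c3o2)cc(OC)c1OC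
A5 | alternative 2 | 3-isopropoxy-4-methoxy-4-[4-oxo-6-(3,4,5-trimethoxyphenyl)-4H-pyran-2-yl]cyclobut-2-en-1-one (racemic) | CC(C)OC1=CC(=O)C1(OC)c1cc(=O)cc(-c2cc(OC)c(OC)c(OC)c2)o1
A6 | alternative 3 | 7-(benzyloxy)-5,8-dihydroxy-2-(3,4,5-trimethoxyphenyl)-4H-chromen-4-one | COc1cc(-c2cc(=O)c3c(O)cc(OCc4ccccc4)c(O)c3o2)cc(OC)c1OC
A7 | alternative 3 | 1-[4-(benzyloxy)-2,5-dihydroxyphenyl]-3-(3,4,5-trimethoxyphenyl)propane-1,3-dione | COc1cc(C(=O)CC(=O)c2cc(O)c(OCc3ccccc3)cc2O)cc(OC)c1OC
A8 | alternative 3 | 2-(benzyloxy)-5-[3-oxo-3-(3,4,5-trimethoxyphenyl)propanoyl]cyclohexa-2,5-diene-1,4-dione | COc1cc(C(=O)CC(=O)C2=CC(=O)C(OCc3ccccc3)=CC2=O)cc(OC)c1OC
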